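**Plan**
1. Retrosynthesis: the succinimide and the C12–C13 bond are cut first (auxiliary-controlled aldol of a C12 aldehyde with a 3-cyanopropanoyl imide, imide closure last). C8=C17, C9–C11 and the C7 oxygen go back to a C7/C9 vinylogous ester, the two chlorines to a C2 silyl enol ether, and ring A is cut last at C1–C10 and C4–C5.
2. Enabling feature: ring A (C1–C5, C10) is functionalised on both C2 and C3 (a latent C2=C3 enol ether), C4 carries both methyls, and the fusion bond C5–C10 is flanked in ring B by C6 and C9. Ring A is therefore the [4+2] adduct of a C1–C4 silyloxydiene on the C5=C10 bond of a benzoquinone that is ring B; the quinone OMe becomes the C7 oxygen and its methyl becomes C20.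
3. Forward order: ring B (quinone) → ring A by Diels–Alder → C6 deoxygenation and trans fusion → ring A dichloride → C11/C12 on C9 → C8 methylene → C7 acetate → aldol → succinimide.
4. Stereochemistry: C10 from the chiral titanium catalyst of the cycloaddition; C5 from Birch protonation; C3 from axial protonation of a chloro-enolate; C2 from α-face hydride then SN2 inversion; C9 and C7 from hydride delivery anti to C20; C12/C13 from the (R)-benzyloxazolidinone.

Key step: step 2

Remark: bicyclic compounds are described with labdane numbering (ring A = C1–C5/C10, ring B = C5–C10, C17 on C8, C20 on C10; β is the face of C20); compound 4 is assumed to be purchased.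

Step 1
Reactants: 1 mesityl oxide
Product: 3 tert-butyldimethyl[(4-methylpenta-1,3-dien-2-yl)oxy]silane, via lithium dienolate 2 (not isolated)
Conditions: LiN(iPr)2, THF, −78 °C; then tBuMe2SiCl, DMPU, −78 → 23 °C
Reagents that add atoms: tert-butyldimethylsilyl chloride, C[Si](C)(Cl)C(C)(C)C
Why: Kinetic deprotonation of the acetyl methyl group gives the cross-conjugated lithium dienolate, and O-silylation (silyl dienol ether synthesis) gives the 2-silyloxydiene; no stereocenter is formed.

Step 2
Reactants: 3 silyloxydiene; 4 2-methoxy-5-methyl-1,4-benzoquinone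
Product: 5 cis-fused adduct (4aS,8aR)-6-(tert-butyldimethylsilyloxy)-2-methoxy-4a,8,8-trimethyl-4a,5,8,8a-tetrahydronaphthalene-1,4-dione (labdane terms: 2-OTBS-Δ2; 5β-H; 6,9-dioxo; 7-OMe-Δ7)
Conditions: (R)-BINOL (20 mol %), TiCl2(OiPr)2 (20 mol %), 4 Å molecular sieves, CH2Cl2, −30 °C
Reagents that add atoms: none
Why: The titanium–BINOL complex binds the quinone through the carbonyl next to the methoxy carbon (future C6) and the methoxy oxygen, which places the largest LUMO coefficient on the methyl-bearing ring carbon (future C10); the nucleophilic CH2 terminus of the diene bonds there first (C1–C10) in a strongly asynchronous [4+2] transition state that may merge into a Mukaiyama–Michael/ring-closure sequence, the CMe2 terminus then bonding to the neighbouring CH (C4–C5). The closest known reaction type is the chiral-Lewis-acid-catalysed Diels–Alder reaction of alkoxy-substituted benzoquinones with silyloxydienes. Ring A is the only ring closed, by intermolecular [4+2] cycloaddition (in the stepwise limit a 6-endo-trig closure of the titanium enolate carbon C5 onto the silyloxyallyl cation terminus C4). C10 is set by the catalyst, which must leave the Si face of the methyl-bearing carbon open to the diene, and C5 follows from suprafacial addition (cis, H β), which does not matter because steps 3–5 re-set it. The step needs site selectivity (the methyl-substituted and not the methoxy-substituted C=C, secured by the vinylogous-ester deactivation of the latter), regioselectivity (CH2 terminus to the future quaternary carbon, secured by the chelated carbonyl and by pairing the unhindered diene end with the hindered dienophile end) and enantioface selectivity (catalyst). Should the (R)-ligand expose the opposite face, the (S)-ligand is used without other change.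

Step 3
Reactants: 5 cis-fused adduct
Product: 7 dienyl triflate (2-OTBS-Δ2; C5=C6 with 6-OTf; 7-OMe-Δ7; 9-oxo), via potassium dienolate 6 (not isolated)
Conditions: KN(SiMe3)2, THF, −78 °C; then PhNTf2, −78 → 0 °C
Reagents that add atoms: N-phenylbis(trifluoromethanesulfonimide), O=S(=O)(N(c1ccccc1)S(=O)(=O)C(F)(F)F)C(F)(F)F
Why: C5–H is the only enolisable hydrogen of 5 (C7 and C8 are sp2, C10 is quaternary), so enolate O-triflation (enol triflate synthesis) is regiospecific and erases the cis C5 centre.

Step 4
Reactants: 7 dienyl triflate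
Product: 8 linear dienone (2-OTBS-Δ2; Δ5; 7-OMe-Δ7; 9-oxo)
Conditions: Pd(OAc)2 (5 mol %), PPh3 (10 mol %), HCO2H, Bu3N, DMF, 40 °C, dark; used crude
Reagents that add atoms: none
Why: Formate reduction of an enol triflate catalysed by zerovalent palladium (oxidative addition, formate exchange, decarboxylation, reductive elimination) replaces the C6 oxygen by hydrogen without touching the silyl enol ether, and the 2,4-cyclohexadienone is used at once to forestall dimerisation; no stereocenter is formed.

Step 5
Reactants: 8 linear dienone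
Product: 11 trans-fused vinylogous ester (5α-H; 7-OMe-Δ7; 9-oxo; 2-OTBS-Δ2), via lithium dienolate 9 (not isolated), via deconjugated ketone 10 (not isolated)
Conditions: Li, NH3/THF, tBuOH (1 equiv), −78 °C; NH4Cl; then DBU (10 mol %), CH2Cl2, 23 °C
Reagents that add atoms: none
Why: Birch-type 1,6-reduction of the dienone protonates the C5 carbanion axially on the α face, anti to C20, which gives the trans ring fusion as in dissolving-metal reductions of octalones, and DBU then moves the remaining double bond into conjugation with the C9 carbonyl.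

Step 6
Reactants: 11 trans-fused vinylogous ester
Product: 12 3α-chloro-2-ketone (7-OMe-Δ7-9-one retained)
Conditions: N-chlorosuccinimide, NaHCO3, THF, −20 → 0 °C
Reagents that add atoms: N-chlorosuccinimide, O=C1CCC(=O)N1Cl
Why: Electrophilic chlorination of the silyl enol ether is regiospecific for C3 and is expected on the axial α face (the β face is blocked by the 4β-methyl), and the resulting C3 configuration is of no consequence because step 7 re-sets it.

Step 7
Reactants: 12 3α-chloro-2-ketone
Product: 15 3β-chloro-2β-alcohol, via chloro enol silane 13 (not isolated), via 3β-chloro ketone 14 (not isolated)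
Conditions: Me3SiOTf, Et3N, CH2Cl2, −20 → 0 °C; solvent switch to THF; Bu4NF, AcOH, −78 °C; then MeOH, CeCl3·7H2O, NaBH4, −78 °C
Reagents that add atoms: none
Why: Soft enolisation of the α-chloro ketone gives the chlorine-bearing enol silane, fluoride/acetic acid protonates the chloro-enolate kinetically on the open axial α face (chlorine equatorial, 3β), and immediate Luche reduction delivers hydride to C2 from the α face because the β face is shielded by the syn-axial 4β- and 10-methyl groups (axial 2β-OH).

Step 8
Reactants: 15 3β-chloro-2β-alcohol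
Product: 17 2α,3β-dichloride (5α-H; 7-OMe-Δ7; 9-oxo), via alkoxyiminium chloride 16 (not isolated)
Conditions: 1-chloro-N,N,2-trimethylprop-1-en-1-amine, CH2Cl2, 0 → 40 °C
Reagents that add atoms: 1-chloro-N,N,2-trimethylprop-1-en-1-amine, CC(C)=C(Cl)N(C)C
Why: Deoxychlorination with an α-chloroenamine runs through an alkoxyiminium chloride and SN2 displacement with inversion, which turns the strained axial 2β-oxygen into the equatorial 2α-chloride, and the cis 3β-chlorine cannot participate to cause retention.

Step 9
Reactants: 17 2α,3β-dichloride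
Product: 19 enone nitrile (7-oxo-Δ8; C9–CH2CN), via tertiary carbinol 18 (not isolated)
Conditions: MeCN, n-BuLi, THF, −78 °C; CeCl3; then 17, −78 → −40 °C; then 1 M HCl, THF, 0 → 23 °C
Reagents that add atoms: acetonitrile, CC#N; water, O
Why: 1,2-Addition of cerium-modified lithioacetonitrile to the vinylogous ester carbonyl and acid-induced allylic transposition with enol ether hydrolysis (Stork–Danheiser sequence) give the C7 ketone with C11/C12 on C9, the diequatorial dichloride having no antiperiplanar hydrogen for elimination and the C9 carbinol centre being lost again.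

Step 10
Reactants: 19 enone nitrile
Product: 23 exocyclic enone (7-oxo-8(17)-ene; 9α-H; C9–CH2CN β), via silyl enol ether 20 (not isolated), via Mannich base 21 (not isolated), via ammonium iodide 22 (not isolated)
Conditions: [(Ph3P)CuH]6 (5 mol %), PhMe2SiH, toluene, 23 °C; then CH2=NMe2+ I−, CH2Cl2, 23 °C; then MeI; then aq. NaHCO3
Reagents that add atoms: N,N-dimethylmethyleneiminium iodide, C=[N+](C)C.[I-]
Why: Copper hydride conjugate reduction delivers hydride to C9 axially on the α face, anti to C20 (side chain β, equatorial), and gives the C7–C8 silyl enol ether regiospecifically, which undergoes a Mannich reaction with the iminium salt before quaternisation and E1cB elimination unveil the C8 methylene.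

Step 11
Reactants: 23 exocyclic enone
Product: 24 7β-hydroxy-8(17)-ene nitrile
Conditions: NaBH4, CeCl3·7H2O, MeOH, −78 °C
Reagents that add atoms: none
Why: Luche 1,2-reduction with axial hydride attack on the α face gives the equatorial 7β-alcohol and leaves the nitrile, the chlorides and the alkene untouched.

Step 12
Reactants: 24 7β-hydroxy nitrile
Product: 26 7β-hydroxy C12 aldehyde, via aluminated aldimine 25 (not isolated)
Conditions: iBu2AlH (2.5 equiv), CH2Cl2, −78 °C; then 1 M HCl, 0 °C
Reagents that add atoms: water, O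
Why: iBu2AlH adds once to the nitrile to give an N-aluminio aldimine that is stable at −78 °C and is hydrolysed on work-up (partial reduction of a nitrile), the hydroxyl being only metallated and no stereocenter being affected.

Step 13
Reactants: 26 7β-hydroxy aldehyde
Product: 27 7β-acetoxy C12 aldehyde
Conditions: Ac2O, pyridine, CH2Cl2, 0 → 23 °C
Reagents that add atoms: acetic anhydride, CC(=O)OC(C)=O
Why: O-Acetylation of the secondary allylic alcohol proceeds under conditions to which the aldehyde is inert, and the C7 configuration is retained.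

Step 14
Reactants: 28 3-cyanopropanoic acid; 29 (R)-4-benzyl-1,3-oxazolidin-2-one
Product: 31 (R)-4-benzyl-3-(3-cyanopropanoyl)-1,3-oxazolidin-2-one, via mixed anhydride 30 (not isolated)
Conditions: tBuCOCl, Et3N, THF, −20 °C; then 29, LiCl, 23 °C
Reagents that add atoms: none
Why: N-Acylation of the oxazolidinone through the mixed pivalic anhydride is the standard imide synthesis and does not touch the auxiliary stereocenter.

Step 15
Reactants: 31 cyanopropanoyl imide; 27 7β-acetoxy aldehyde
Product: 33 syn-aldol adduct (12S,13R), via boron enolate 32 (not isolated)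
Conditions: Bu2BOTf, iPr2NEt, CH2Cl2, 0 °C; then 27, −78 → 0 °C; pH 7 buffer, MeOH, 30% H2O2, 0 °C
Reagents that add atoms: none
Why: In the Evans syn-aldol reaction the (Z)-boron enolate reacts through a closed chair transition state on the enolate face opposite to the benzyl group, which with the (R)-auxiliary sets 12S and 13R independently of the remote C9 centre.

Step 16
Reactants: 33 syn-aldol adduct
Product: 35 haterumaimide A, via primary amide 34 (not isolated)
Conditions: [PtH(PMe2OH)(PMe2O)2H] (5 mol %), EtOH/H2O 4:1, 70 °C; then Et3N, 4-(dimethylamino)pyridine (10 mol %), CH2Cl2, 23 °C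
Reagents that add atoms: water, O
Why: Platinum-catalysed hydration turns the nitrile into the primary amide under neutral conditions, and the amide nitrogen is then acylated intramolecularly by the activated N-acyloxazolidinone carbonyl (5-exo-trig acyl transfer), which closes the succinimide and releases the auxiliary without touching C12, C13 or the acetate.

**Compound list**
1 | mesityl oxide (4-methylpent-3-en-2-one) | CC(=O)C=C(C)C | starting material
2 | lithium 4-methylpenta-1,3-dien-2-olate | [Li+].[O-]C(=C)C=C(C)C | intermediate (not isolated)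
3 | tert-butyldimethyl[(4-methylpenta-1,3-dien-2-yl)oxy]silane | C=C(O[Si](C)(C)C(C)(C)C)C=C(C)C | intermediate
4 | 2-methoxy-5-methyl-1,4-benzoquinone | CC1=CC(=O)C(OC)=CC1=O | starting material
5 | (4aS,8aR)-6-(tert-butyldimethylsilyloxy)-2-methoxy-4a,8,8-trimethyl-4a,5,8,8a-tetrahydronaphthalene-1,4-dione (cis adduct) | O=C1C=C(OC)C(=O)[C@@H]2C(C)(C)C=C(O[Si](C)(C)C(C)(C)C)C[C@@]21C | intermediate
6 | potassium C5=C6 dienolate of 5 | O=C1C=C(OC)C([O-])=C2C(C)(C)C=C(O[Si](C)(C)C(C)(C)C)C[C@@]21C.[K+] | intermediate (not isolated)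
7 | dienyl triflate (2-OTBS-Δ2; Δ5; 6-OTf; 7-OMe-Δ7; 9-oxo) | O=C1C=C(OC)C(OS(=O)(=O)C(F)(F)F)=C2C(C)(C)C=C(O[Si](C)(C)C(C)(C)C)C[C@@]21C | intermediate
8 | linear dienone (2-OTBS-Δ2; Δ5; 7-OMe-Δ7; 9-oxo) | O=C1C=C(OC)C=C2C(C)(C)C=C(O[Si](C)(C)C(C)(C)C)C[C@@]21C | intermediate
9 | lithium dienolate (5α-H; 9-OLi-Δ8; 7-OMe-Δ6) | [Li+].[O-]C1=CC(OC)=C[C@H]2C(C)(C)C=C(O[Si](C)(C)C(C)(C)C)C[C@@]21C | intermediate (not isolated)
10 | deconjugated ketone (5α-H; 9-oxo; 7-OMe-Δ6) | O=C1CC(OC)=C[C@H]2C(C)(C)C=C(O[Si](C)(C)C(C)(C)C)C[C@@]21C | intermediate (not isolated)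
11 | trans-fused vinylogous ester (5α-H; 7-OMe-Δ7; 9-oxo; 2-OTBS-Δ2) | O=C1C=C(OC)C[C@H]2C(C)(C)C=C(O[Si](C)(C)C(C)(C)C)C[C@@]21C | intermediate
12 | 3α-chloro-2-ketone (7-OMe-Δ7; 9-oxo) | O=C1C=C(OC)C[C@H]2C(C)(C)[C@H](Cl)C(=O)C[C@@]21C | intermediate
13 | 3-chloro-2-(trimethylsilyloxy)-Δ2 enol silane | O=C1C=C(OC)C[C@H]2C(C)(C)C(Cl)=C(O[Si](C)(C)C)C[C@@]21C | intermediate (not isolated)
14 | 3β-chloro-2-ketone | O=C1C=C(OC)C[C@H]2C(C)(C)[C@@H](Cl)C(=O)C[C@@]21C | intermediate (not isolated)
15 | 3β-chloro-2β-alcohol | O=C1C=C(OC)C[C@H]2C(C)(C)[C@@H](Cl)[C@@H](O)C[C@@]21C | intermediate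
16 | 2β-alkoxyiminium chloride of 15 | O=C1C=C(OC)C[C@H]2C(C)(C)[C@@H](Cl)[C@@H](OC(C(C)C)=[N+](C)C)C[C@@]21C.[Cl-] | intermediate (not isolated)
17 | 2α,3β-dichloride (7-OMe-Δ7; 9-oxo) | O=C1C=C(OC)C[C@H]2C(C)(C)[C@@H](Cl)[C@H](Cl)C[C@@]21C | intermediate
18 | 9α-(cyanomethyl)-9β-hydroxy carbinol (7-OMe-Δ7) | N#CC[C@]1(O)C=C(OC)C[C@H]2C(C)(C)[C@@H](Cl)[C@H](Cl)C[C@@]21C | intermediate (not isolated)
19 | enone nitrile (2α,3β-dichloro; 7-oxo-Δ8; C9–CH2CN) | N#CCC1=CC(=O)C[C@H]2C(C)(C)[C@@H](Cl)[C@H](Cl)C[C@@]21C | intermediate
20 | 7-(dimethylphenylsilyloxy)-Δ7 enol ether (9α-H) | C1=C(O[Si](C)(C)c3ccccc3)C[C@H]2C(C)(C)[C@@H](Cl)[C@H](Cl)C[C@]2(C)[C@H]1CC#N | intermediate (not isolated)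
21 | 8α-(dimethylaminomethyl)-7-ketone (C8 configuration inconsequential) | CN(C)C[C@@H]1C(=O)C[C@H]2C(C)(C)[C@@H](Cl)[C@H](Cl)C[C@]2(C)[C@H]1CC#N | intermediate (not isolated)
22 | 8α-(trimethylammoniomethyl)-7-ketone iodide | C[N+](C)(C)C[C@@H]1C(=O)C[C@H]2C(C)(C)[C@@H](Cl)[C@H](Cl)C[C@]2(C)[C@H]1CC#N.[I-] | intermediate (not isolated)
23 | exocyclic enone (7-oxo-8(17)-ene; 9α-H; C9–CH2CN) | C=C1C(=O)C[C@H]2C(C)(C)[C@@H](Cl)[C@H](Cl)C[C@]2(C)[C@H]1CC#N | intermediate
24 | 7β-hydroxy-8(17)-ene nitrile | C=C1[C@@H](O)C[C@H]2C(C)(C)[C@@H](Cl)[C@H](Cl)C[C@]2(C)[C@H]1CC#N | intermediate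
25 | O,N-bis(diisobutylaluminio) aldimine | C=C1[C@@H](O[Al](CC(C)C)CC(C)C)C[C@H]2C(C)(C)[C@@H](Cl)[C@H](Cl)C[C@]2(C)[C@H]1CC=N[Al](CC(C)C)CC(C)C | intermediate (not isolated)
26 | 7β-hydroxy C12 aldehyde | C=C1[C@@H](O)C[C@H]2C(C)(C)[C@@H](Cl)[C@H](Cl)C[C@]2(C)[C@H]1CC=O | intermediate
27 | 7β-acetoxy C12 aldehyde | C=C1[C@@H](OC(C)=O)C[C@H]2C(C)(C)[C@@H](Cl)[C@H](Cl)C[C@]2(C)[C@H]1CC=O | intermediate
28 | 3-cyanopropanoic acid | N#CCCC(=O)O | starting material
29 | (R)-4-benzyl-1,3-oxazolidin-2-one | O=C1N[C@H](Cc2ccccc2)CO1 | starting material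
30 | 3-cyanopropanoic pivalic anhydride | N#CCCC(=O)OC(=O)C(C)(C)C | intermediate (not isolated)
31 | (R)-4-benzyl-3-(3-cyanopropanoyl)-1,3-oxazolidin-2-one | N#CCCC(=O)N1[C@H](Cc2ccccc2)COC1=O | intermediate
32 | (Z)-dibutylboron enolate of 31 | CCCC[B](CCCC)O/C(=C\CC#N)N1[C@H](Cc2ccccc2)COC1=O | intermediate (not isolated)
33 | syn-aldol adduct (12S,13R; C13 bears CH2CN and the acyloxazolidinone) | C=C1[C@@H](OC(C)=O)C[C@H]2C(C)(C)[C@@H](Cl)[C@H](Cl)C[C@]2(C)[C@H]1C[C@H](O)[C@H](C(=O)N3[C@H](Cc4ccccc4)COC3=O)CC#N | intermediate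
34 | primary amide of 33 | C=C1[C@@H](OC(C)=O)C[C@H]2C(C)(C)[C@@H](Cl)[C@H](Cl)C[C@]2(C)[C@H]1C[C@H](O)[C@H](C(=O)N3[C@H](Cc4ccccc4)COC3=O)CC(N)=O | intermediate (not isolated)
35 | haterumaimide A | C=C1[C@@H](OC(C)=O)C[C@H]2C(C)(C)[C@@H](Cl)[C@H](Cl)C[C@]2(C)[C@H]1C[C@H](O)[C@H]1CC(=O)NC1=O | target

**Step count**
Total: 16 steps. Longest linear sequence: 15 steps (steps 1–13, 15, 16).

**Steps most likely to fail**

Step 2. The closure at the fully substituted diene terminus may lag so far behind the first bond formation that the reaction stops after conjugate addition, or enantioface discrimination may be poor with so hindered a diene. The fallback sets out from 3 and 4 and runs the annulation as two separate polar events. Catalysed Mukaiyama–Michael addition with aqueous work-up should give the open-chain dione (5S)-2-methoxy-5-methyl-5-(4-methyl-2-oxopent-3-en-1-yl)cyclohex-2-ene-1,4-dione F1. Treatment with tBuMe2SiOTf/Et3N should then close ring A by intramolecular Mukaiyama–Michael addition of the C5 silyl enol ether to the β,β-dimethyl enone, the silyl group ending on the C2 enolate oxygen. This comes back to the route at 5, as a C5 epimer mixture that is harmless because step 3 removes this centre.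

Step 7. Enolisation of 12 may go towards C1 instead of C3, or the kinetically formed equatorial chloride may revert to the axial epimer by re-enolisation before hydride arrives. The fallback sets out from 11 and sets C3 by nucleophilic chloride with inversion instead of by protonation. Rubottom oxidation (m-CPBA on the α face, then HF·pyridine) should give the 3α-hydroxy-2-ketone F2, and Tf2O/2,6-lutidine the 3α-triflyloxy-2-ketone F3. SN2 displacement with LiCl in DMF at the carbonyl-activated C3 should give 14, which is reduced with NaBH4/CeCl3·7H2O as before. The route is rejoined at 15.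

Step 10. Hydride transfer from copper to the neopentyl-like β-carbon C9 may be too slow, or the exocyclic double bond may move into the ring during the elimination. The fallback sets out from 19 and separates reduction from enolate formation. Hydrogenation (H2, palladium on carbon, EtOAc; delivery on the α face) should give the saturated 7-ketone F4. Kinetic enolisation with LiN(SiMe3)2 at −78 °C is expected at C8, because C6 is shielded by the 4α-methyl group, and Mannich reaction with CH2=NMe2+ I− gives 21. Methylation and buffered elimination via 22 come back to the route at 23.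

**Further compounds**
F1 | step 2 | (5S)-2-methoxy-5-methyl-5-(4-methyl-2-oxopent-3-en-1-yl)cyclohex-2-ene-1,4-dione | O=C1C=C(OC)C(=O)C[C@]1(C)CC(=O)C=C(C)C
F2 | step 7 | 3α-hydroxy-2-ketone (5α-H; 7-OMe-Δ7; 9-oxo) | O=C1C=C(OC)C[C@H]2C(C)(C)[C@H](O)C(=O)C[C@@]21C
F3 | step 7 | 3α-triflyloxy-2-ketone (5α-H; 7-OMe-Δ7; 9-oxo) | O=C1C=C(OC)C[C@H]2C(C)(C)[C@H](OS(=O)(=O)C(F)(F)F)C(=O)C[C@@]21C
F4 | step 10 | saturated 7-ketone (2α,3β-dichloro; 9α-H; C9–CH2CN β) | C1C(=O)C[C@H]2C(C)(C)[C@@H](Cl)[C@H](Cl)C[C@]2(C)[C@H]1CC#N
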